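The route cuts the C5–isopropyl and C6–O bonds of the cyclohexenone (ring A) in a single disconnection. It exploits the contiguous array C1(=O)–C6(O)–C5(isopropyl). Alpha carbon C6 calls for an electrophilic oxygen and beta carbon C5 for a nucleophilic isopropyl, which is the polarity of an enone C5=C6–C1=O. The precursor is therefore a quinone monoketal: a cross-conjugated dienone with the silylated hydroxymethyl arm on C2 and a dimethyl ketal storing the C4 oxygen. In one flask, Cu(OTf)2 and a chiral phosphoramidite move isopropyl from zinc to C5, and the zinc enolate is then hydroxylated at C6. This sets both stereocentres trans. C4 is unmasked, reduced and esterified afterwards.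

Key step: step 4

Remark on the target: it is read as (4S,5S,6R), with the Z ester (angelate) on C4–O cis to isopropyl and the E ester (tiglate) on C6–O trans to isopropyl.
Remark on numbering: every name keeps the target numbering (C1 carbonyl carbon, C2 hydroxymethyl-bearing carbon, C3 vinylic CH, C4, C5 isopropyl carbon, C6). Tigloyl is (E)-2-methylbut-2-enoyl and angeloyl is (Z)-2-methylbut-2-enoyl.
Assumption on the catalyst: the (S,R,R) ligand is taken to attack the same enone face as in cyclohex-2-enone, which corresponds to 5R in the adduct. If the sense were opposite, the equally available (R,S,S) ligand would be used.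
Assumption on C1: the temporary carbinol is drawn as the expected 1R epimer (oxygen trans to the C6 ester). The 1S epimer would follow the same steps, and both converge when C1 is reoxidised.

Step 1
Reactants: 1 2-hydroxy-5-methoxybenzaldehyde
Product: 2 2-(hydroxymethyl)-4-methoxyphenol
Conditions: NaBH4, MeOH, 0 °C; aq NH4Cl
Reagents that add atoms: none
Why: Borohydride reduction of an aryl aldehyde is fast, leaves the phenol and the aryl ether alone, and creates no stereocentre.

Step 2
Reactants: 2 2-(hydroxymethyl)-4-methoxyphenol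
Product: 3 2-[(tert-butyldimethylsilyloxy)methyl]-4-methoxyphenol
Conditions: TBSCl (1.05 equiv), imidazole, CH2Cl2, 0 °C
Reagents that add atoms: tert-butyldimethylsilyl chloride, CC(C)(C)[Si](C)(C)Cl
Why: In this chemoselective O-silylation with one equivalent of chlorosilane, the primary benzylic hydroxyl is the better nucleophile under weakly basic conditions, whereas the phenol is hydrogen-bonded to the neighbouring oxygen, is not deprotonated by imidazole and should stay free.

Step 3
Reactants: 3 2-[(tert-butyldimethylsilyloxy)methyl]-4-methoxyphenol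
Product: 4 2-[(tert-butyldimethylsilyloxy)methyl]-4,4-dimethoxycyclohexa-2,5-dien-1-one
Conditions: PhI(OAc)2 (1.05 equiv), MeOH, 0 °C; aq NaHCO3
Reagents that add atoms: methanol, CO
Why: In this oxidative dearomatisation of a para-methoxyphenol by a trivalent iodine reagent, the phenol oxygen binds iodine and methanol is captured at the para carbon C4, where the resident methoxy group best stabilises the developing positive charge, which is the standard entry to quinone monoketals.

Step 4
Reactants: 4 2-[(tert-butyldimethylsilyloxy)methyl]-4,4-dimethoxycyclohexa-2,5-dien-1-one, 5 diisopropylzinc, 6 2-(phenylsulfonyl)-3-phenyloxaziridine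
Product: 8 (5R,6R)-2-[(tert-butyldimethylsilyloxy)methyl]-6-hydroxy-5-isopropyl-4,4-dimethoxycyclohex-2-en-1-one, via isopropylzinc dienolate 7 (not isolated)
Conditions: Cu(OTf)2 (3 mol %), (S,R,R)-O,O'-(1,1'-binaphthyl-2,2'-diyl)-N,N-bis(1-phenylethyl)phosphoramidite (6 mol %), 5 (1.3 equiv), toluene, −25 °C; then cannulate into 6 (2.5 equiv), THF, −78 to −30 °C; aq NH4Cl
Reagents that add atoms: diisopropylzinc (5), CC(C)[Zn]C(C)C; 2-(phenylsulfonyl)-3-phenyloxaziridine (6), O=S(=O)(c1ccccc1)N1OC1c1ccccc1
Why: Proposed new method: diisopropylzinc reduces Cu(OTf)2 to a ligated monovalent copper alkyl, which binds the C5=C6 alkene of 4 as a pi-complex while zinc activates the C1 carbonyl, passes through a trivalent copper species bonded to C5 and forms the C5–isopropyl bond by reductive elimination, leaving isopropylzinc dienolate 7. C6 of 7 then attacks the oxaziridine oxygen of 6 in an SN2-type displacement that breaks the weak N–O bond, and the zinc hemiaminal collapses to the C6 zinc alkoxide and the sulfonylimine, so two bonds are made and no ring is closed. The closest known reaction types are the copper–phosphoramidite addition of dialkylzincs to 4,4-dialkoxycyclohexadienones with capture of the zinc enolate by aldehydes or silyl triflates, and the oxaziridine hydroxylation of lithium, sodium or potassium enolates; only the direct pairing of a zinc enolate with the oxaziridine is untested, and THF as donor cosolvent, inverse addition and excess oxidant are chosen to raise enolate reactivity, to consume leftover C–Zn bonds and to keep the enolate away from the imine by-product. C5 is controlled by the ligand, which selects one face of the planar dienone (the faces are otherwise equivalent because C4 carries two identical methoxy groups), whereas C6 is controlled by the substrate: in the flattened dienolate the isopropyl group stands pseudoaxial to avoid the ketal, so oxygen arrives on the opposite face and gives the trans product, which is also the more stable epimer should equilibration next to the ketone occur. The step needs C5 over C3 regioselectivity, secured by the C2 silyloxymethyl group because alpha-substituted enone arms bind copper poorly and react far more slowly than unsubstituted ones, and it needs the ring to stay non-aromatic, secured by the fully substituted ketal carbon C4.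

Step 5
Reactants: 8 (5R,6R)-2-[(tert-butyldimethylsilyloxy)methyl]-6-hydroxy-5-isopropyl-4,4-dimethoxycyclohex-2-en-1-one, 9 tigloyl chloride
Product: 10 (5R,6R)-2-[(tert-butyldimethylsilyloxy)methyl]-5-isopropyl-4,4-dimethoxy-6-(tigloyloxy)cyclohex-2-en-1-one
Conditions: 9 (1.5 equiv), pyridine, 4-(dimethylamino)pyridine (cat.), CH2Cl2, 0 °C to rt
Reagents that add atoms: tigloyl chloride (9), C/C=C(\C)C(=O)Cl
Why: In this acid chloride acylation under nucleophilic catalysis, the E acyl geometry is the stable one and cannot drift, the C6–O bond is untouched so C6 keeps its configuration, and the trans C5/C6 arrangement is the thermodynamic one should any enolisation occur.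

Step 6
Reactants: 10 (5R,6R)-2-[(tert-butyldimethylsilyloxy)methyl]-5-isopropyl-4,4-dimethoxy-6-(tigloyloxy)cyclohex-2-en-1-one
Product: 12 (1R,5R,6R)-2-[(tert-butyldimethylsilyloxy)methyl]-1-hydroxy-5-isopropyl-6-(tigloyloxy)cyclohex-2-en-4-one, via allylic alcohol ketal 11 (not isolated)
Conditions: NaBH4, CeCl3·7H2O, MeOH, −78 °C; then AcOH/H2O (1:1), 0 °C to rt
Reagents that add atoms: water, O
Why: In this Luche 1,2-reduction followed by ketal hydrolysis in the same flask, the hard cerium-modified borohydride attacks only the C1 carbonyl, expected along the pseudoaxial line to place the temporary C1 hydroxyl trans to the C6 ester, and once C1 is no longer a carbonyl the C4 ketal is an ordinary allylic ketal whose oxocarbenium ion forms in dilute acetic acid, which the primary silyl ether and the tiglate tolerate.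

Step 7
Reactants: 12 (1R,5R,6R)-2-[(tert-butyldimethylsilyloxy)methyl]-1-hydroxy-5-isopropyl-6-(tigloyloxy)cyclohex-2-en-4-one
Product: 13 (1R,5R,6R)-2-[(tert-butyldimethylsilyloxy)methyl]-5-isopropyl-6-(tigloyloxy)-1-(triethylsilyloxy)cyclohex-2-en-4-one
Conditions: TESOTf (1.2 equiv), 2,6-lutidine, CH2Cl2, −78 °C
Reagents that add atoms: triethylsilyl trifluoromethanesulfonate, CC[Si](CC)(CC)OS(=O)(=O)C(F)(F)F
Why: Silyl triflate protection with a hindered pyridine base at low temperature is fast enough for the flanked C1 hydroxyl and too weakly basic to enolise the C4 ketone, so neither beta-elimination of the C6 tiglate nor epimerisation at C5 is expected.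

Step 8
Reactants: 13 (1R,5R,6R)-2-[(tert-butyldimethylsilyloxy)methyl]-5-isopropyl-6-(tigloyloxy)-1-(triethylsilyloxy)cyclohex-2-en-4-one
Product: 14 (1R,4S,5S,6R)-2-[(tert-butyldimethylsilyloxy)methyl]-5-isopropyl-6-(tigloyloxy)-1-(triethylsilyloxy)cyclohex-2-en-4-ol
Conditions: LiBH(s-Bu)3 (1.1 equiv), THF, −78 °C; aq NH4Cl
Reagents that add atoms: none
Why: In this steric-approach-controlled 1,2-reduction with a bulky trialkylborohydride, isopropyl and tiglate sit pseudoequatorial, so the reagent should avoid the axial line and attack C4 equatorially on the face opposite isopropyl, giving the pseudoaxial alcohol cis to isopropyl (the menthone-to-neomenthol pattern), while the fully substituted beta carbon C2 disfavours conjugate hydride delivery and the ester is inert at −78 °C.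

Step 9
Reactants: 14 (1R,4S,5S,6R)-2-[(tert-butyldimethylsilyloxy)methyl]-5-isopropyl-6-(tigloyloxy)-1-(triethylsilyloxy)cyclohex-2-en-4-ol, 15 angelic acid
Product: 17 (1R,4S,5S,6R)-4-(angeloyloxy)-2-[(tert-butyldimethylsilyloxy)methyl]-5-isopropyl-6-(tigloyloxy)-1-(triethylsilyloxy)cyclohex-2-ene, via angelic 2,4,6-trichlorobenzoic anhydride 16 (not isolated)
Conditions: 15, 2,4,6-trichlorobenzoyl chloride, Et3N, toluene, rt; then 14, toluene, 80 °C
Reagents that add atoms: angelic acid (15), C/C=C(/C)C(=O)O; 2,4,6-trichlorobenzoyl chloride, O=C(Cl)c1c(Cl)cc(Cl)cc1Cl (atoms retained only in 16)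
Why: In this Yamaguchi-type mixed-anhydride esterification run without a nucleophilic catalyst, the alcohol attacks the less shielded angeloyl carbonyl of 16, the absence of any Michael donor closes the addition–elimination pathway that turns Z acyl groups into E, and C4 keeps its configuration because only the O–H bond is broken.

Step 10
Reactants: 17 (1R,4S,5S,6R)-4-(angeloyloxy)-2-[(tert-butyldimethylsilyloxy)methyl]-5-isopropyl-6-(tigloyloxy)-1-(triethylsilyloxy)cyclohex-2-ene
Product: 18 (1R,4S,5S,6R)-4-(angeloyloxy)-2-[(tert-butyldimethylsilyloxy)methyl]-5-isopropyl-6-(tigloyloxy)cyclohex-2-en-1-ol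
Conditions: pyridinium p-toluenesulfonate (cat.), MeOH/CH2Cl2, 0 °C
Reagents that add atoms: none
Why: Acid-catalysed methanolysis distinguishes the two silyl ethers by the bulk on silicon, the triethylsilyl ether being solvolysed much faster than the tert-butyldimethylsilyl ether, and the weakly acidic medium does not promote migration of the neighbouring tiglate.

Step 11
Reactants: 18 (1R,4S,5S,6R)-4-(angeloyloxy)-2-[(tert-butyldimethylsilyloxy)methyl]-5-isopropyl-6-(tigloyloxy)cyclohex-2-en-1-ol
Product: 19 (4S,5S,6R)-4-(angeloyloxy)-2-[(tert-butyldimethylsilyloxy)methyl]-5-isopropyl-6-(tigloyloxy)cyclohex-2-en-1-one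
Conditions: Dess–Martin periodinane, CH2Cl2, 0 °C to rt; aq Na2S2O3/NaHCO3
Reagents that add atoms: none
Why: Dess–Martin oxidation converts the secondary allylic alcohol into the enone under nearly neutral conditions, erasing the temporary C1 centre without disturbing the esters, the silyl ether or the C6 centre, whose trans relation to isopropyl is in any case the stable one.

Step 12
Reactants: 19 (4S,5S,6R)-4-(angeloyloxy)-2-[(tert-butyldimethylsilyloxy)methyl]-5-isopropyl-6-(tigloyloxy)cyclohex-2-en-1-one
Product: 20 (4S,5S,6R)-4-(angeloyloxy)-2-(hydroxymethyl)-5-isopropyl-6-(tigloyloxy)cyclohex-2-en-1-one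
Conditions: HF·pyridine, pyridine, THF, 0 °C to rt
Reagents that add atoms: none
Why: Fluoride-mediated desilylation under buffered acidic conditions removes the primary silyl ether through formation of the strong Si–F bond and avoids the basic media that could epimerise C6, shift acyl groups or isomerise the angelate.

Compound list
1 | 2-hydroxy-5-methoxybenzaldehyde | COc1ccc(O)c(C=O)c1 | starting material
2 | 2-(hydroxymethyl)-4-methoxyphenol | COc1ccc(O)c(CO)c1 | intermediate
3 | 2-[(tert-butyldimethylsilyloxy)methyl]-4-methoxyphenol | COc1ccc(O)c(CO[Si](C)(C)C(C)(C)C)c1 | intermediate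
4 | 2-[(tert-butyldimethylsilyloxy)methyl]-4,4-dimethoxycyclohexa-2,5-dien-1-one | COC1(OC)C=CC(=O)C(CO[Si](C)(C)C(C)(C)C)=C1 | intermediate
5 | diisopropylzinc | CC(C)[Zn]C(C)C | starting material
6 | 2-(phenylsulfonyl)-3-phenyloxaziridine (racemic) | O=S(=O)(c1ccccc1)N1OC1c1ccccc1 | starting material
7 | (5R)-isopropylzinc dienolate of the conjugate adduct (C1–O–Zn, C1=C6, C2=C3) | COC1(OC)C=C(CO[Si](C)(C)C(C)(C)C)C(O[Zn]C(C)C)=C[C@H]1C(C)C | intermediate
8 | (5R,6R)-2-[(tert-butyldimethylsilyloxy)methyl]-6-hydroxy-5-isopropyl-4,4-dimethoxycyclohex-2-en-1-one | COC1(OC)C=C(CO[Si](C)(C)C(C)(C)C)C(=O)[C@H](O)[C@H]1C(C)C | intermediate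
9 | tigloyl chloride, (E)-2-methylbut-2-enoyl chloride | C/C=C(\C)C(=O)Cl | starting material
10 | (5R,6R)-2-[(tert-butyldimethylsilyloxy)methyl]-5-isopropyl-4,4-dimethoxy-6-(tigloyloxy)cyclohex-2-en-1-one | COC1(OC)C=C(CO[Si](C)(C)C(C)(C)C)C(=O)[C@H](OC(=O)/C(C)=C/C)[C@H]1C(C)C | intermediate
11 | (1R,5R,6R)-2-[(tert-butyldimethylsilyloxy)methyl]-5-isopropyl-4,4-dimethoxy-6-(tigloyloxy)cyclohex-2-en-1-ol | COC1(OC)C=C(CO[Si](C)(C)C(C)(C)C)[C@@H](O)[C@H](OC(=O)/C(C)=C/C)[C@H]1C(C)C | intermediate
12 | (1R,5R,6R)-2-[(tert-butyldimethylsilyloxy)methyl]-1-hydroxy-5-isopropyl-6-(tigloyloxy)cyclohex-2-en-4-one | O=C1C=C(CO[Si](C)(C)C(C)(C)C)[C@@H](O)[C@H](OC(=O)/C(C)=C/C)[C@H]1C(C)C | intermediate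
13 | (1R,5R,6R)-2-[(tert-butyldimethylsilyloxy)methyl]-5-isopropyl-6-(tigloyloxy)-1-(triethylsilyloxy)cyclohex-2-en-4-one | O=C1C=C(CO[Si](C)(C)C(C)(C)C)[C@@H](O[Si](CC)(CC)CC)[C@H](OC(=O)/C(C)=C/C)[C@H]1C(C)C | intermediate
14 | (1R,4S,5S,6R)-2-[(tert-butyldimethylsilyloxy)methyl]-5-isopropyl-6-(tigloyloxy)-1-(triethylsilyloxy)cyclohex-2-en-4-ol (C4–OH cis to isopropyl) | O[C@H]1C=C(CO[Si](C)(C)C(C)(C)C)[C@@H](O[Si](CC)(CC)CC)[C@H](OC(=O)/C(C)=C/C)[C@H]1C(C)C | intermediate
15 | angelic acid, (Z)-2-methylbut-2-enoic acid | C/C=C(/C)C(=O)O | starting material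
16 | angelic 2,4,6-trichlorobenzoic anhydride | C/C=C(/C)C(=O)OC(=O)c1c(Cl)cc(Cl)cc1Cl | intermediate
17 | (1R,4S,5S,6R)-4-(angeloyloxy)-2-[(tert-butyldimethylsilyloxy)methyl]-5-isopropyl-6-(tigloyloxy)-1-(triethylsilyloxy)cyclohex-2-ene | C/C=C(/C)C(=O)O[C@H]1C=C(CO[Si](C)(C)C(C)(C)C)[C@@H](O[Si](CC)(CC)CC)[C@H](OC(=O)/C(C)=C/C)[C@H]1C(C)C | intermediate
18 | (1R,4S,5S,6R)-4-(angeloyloxy)-2-[(tert-butyldimethylsilyloxy)methyl]-5-isopropyl-6-(tigloyloxy)cyclohex-2-en-1-ol | C/C=C(/C)C(=O)O[C@H]1C=C(CO[Si](C)(C)C(C)(C)C)[C@@H](O)[C@H](OC(=O)/C(C)=C/C)[C@H]1C(C)C | intermediate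
19 | (4S,5S,6R)-4-(angeloyloxy)-2-[(tert-butyldimethylsilyloxy)methyl]-5-isopropyl-6-(tigloyloxy)cyclohex-2-en-1-one | C/C=C(/C)C(=O)O[C@H]1C=C(CO[Si](C)(C)C(C)(C)C)C(=O)[C@H](OC(=O)/C(C)=C/C)[C@H]1C(C)C | intermediate
20 | (4S,5S,6R)-4-(angeloyloxy)-2-(hydroxymethyl)-5-isopropyl-6-(tigloyloxy)cyclohex-2-en-1-one (CNP0293256.3) | C/C=C(/C)C(=O)O[C@H]1C=C(CO)C(=O)[C@H](OC(=O)/C(C)=C/C)[C@H]1C(C)C | target

Total step count: 12. Longest linear sequence: 12 steps (1 to 20).

Steps most likely to fail

1. Step 4 (the labelled step).
- What may go wrong: oxygen transfer to the zinc enolate may be too slow. Protonation on work-up, oxidation of leftover C–Zn bonds or Mannich-type capture of the enolate by the imine by-product would then take over. Incomplete facial control at C6 is a lesser concern.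
- Fallback, known chemistry only, setting out from 4 and returning at 8: the copper-catalysed conjugate addition is run alone with the same catalyst. Dienolate 7 is trapped with TMSOTf to give the (5R)-trimethylsilyl dienol ether F1. Rubottom oxidation (mCPBA, NaHCO3, CH2Cl2, −20 °C) epoxidises the electron-rich C1=C6 bond anti to isopropyl and, after silyl migration, gives the (5R,6R)-6-trimethylsilyloxy ketone F2. Citric acid in MeOH then removes the trimethylsilyl group and returns to 8.

2. Step 9.
- What may go wrong: acylation of the pseudoaxial C4 hydroxyl, crowded by the cis isopropyl group, may be slow. Prolonged heating would then allow Z to E drift of the acyl donor or dehydration of the allylic alcohol.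
- Fallback, setting out from 14 and returning at 17: the Z alkene is built on an ester that is already in place. Alcohol 14 is esterified with 2-[bis(2,2,2-trifluoroethoxy)phosphoryl]propanoic acid (DCC, 4-(dimethylamino)pyridine, CH2Cl2) to give the C4 phosphonopropionate F3. Still–Gennari olefination of F3 with acetaldehyde (KN(SiMe3)2, 18-crown-6, THF, −78 °C) then gives the angelate 17.

3. Step 8.
- What may go wrong: facial selectivity at C4 may be poor, because the enone offers only one axial hydrogen to steer the bulky hydride. Some conjugate hydride delivery, or base-induced loss of the tiglate, is also possible.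
- Fallback, setting out from 13 and returning at 17: the opposite selectivity is accepted and corrected during esterification. Luche reduction (NaBH4, CeCl3·7H2O, MeOH, −78 °C) should follow the axial line and give the pseudoequatorial (4R)-alcohol F4, trans to isopropyl. Mitsunobu esterification of F4 with angelic acid 15 (PPh3, DIAD, toluene, 0 °C) then inverts C4 by SN2 displacement. The acid acts only as a carboxylate nucleophile, so its Z geometry is preserved and 17 is reached directly.

Further compounds
F1 | step 4 | (5R)-2-[(tert-butyldimethylsilyloxy)methyl]-5-isopropyl-4,4-dimethoxy-1-(trimethylsilyloxy)cyclohexa-1(6),2-diene | COC1(OC)C=C(CO[Si](C)(C)C(C)(C)C)C(O[Si](C)(C)C)=C[C@H]1C(C)C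
F2 | step 4 | (5R,6R)-2-[(tert-butyldimethylsilyloxy)methyl]-5-isopropyl-4,4-dimethoxy-6-(trimethylsilyloxy)cyclohex-2-en-1-one | COC1(OC)C=C(CO[Si](C)(C)C(C)(C)C)C(=O)[C@H](O[Si](C)(C)C)[C@H]1C(C)C
F3 | step 9 | (1R,4S,5S,6R)-4-{2-[bis(2,2,2-trifluoroethoxy)phosphoryl]propanoyloxy}-2-[(tert-butyldimethylsilyloxy)methyl]-5-isopropyl-6-(tigloyloxy)-1-(triethylsilyloxy)cyclohex-2-ene (both epimers at the phosphonate carbon) | CC(C(=O)O[C@H]1C=C(CO[Si](C)(C)C(C)(C)C)[C@@H](O[Si](CC)(CC)CC)[C@H](OC(=O)/C(C)=C/C)[C@H]1C(C)C)P(=O)(OCC(F)(F)F)OCC(F)(F)F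
F4 | step 8 | (1R,4R,5S,6R)-2-[(tert-butyldimethylsilyloxy)methyl]-5-isopropyl-6-(tigloyloxy)-1-(triethylsilyloxy)cyclohex-2-en-4-ol (C4–OH trans to isopropyl) | O[C@@H]1C=C(CO[Si](C)(C)C(C)(C)C)[C@@H](O[Si](CC)(CC)CC)[C@H](OC(=O)/C(C)=C/C)[C@H]1C(C)C
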